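Locants used throughout (chamigrane numbering, not lowest-locant rules): ring B is C1–C5 plus the spiro carbon C6 (Br on C2; Cl and CH3 on C3); ring A is C6–C11 (methylene on C7, ketone C8, C9=C10 with Br on C10, two CH3 on C11).

## Analysis of the target

The target is a spiro[5.5]undecane in which ring A (C6–C11) is a cross-conjugated dienone: an exocyclic methylene on C7, the ketone at C8, a C9=C10 double bond bearing bromine on C10, and a gem-dimethyl carbon C11 directly bonded to the spiro carbon C6. Ring B (C1–C6) is saturated and carries a secondary bromide on C2 and a tertiary chloride plus a methyl group on C3. There are three stereocentres, C2 (S), C3 (S) and C6 (S). Bromine and chlorine are trans; in the ring-B chair that keeps the bulky C11 equatorial both halogens are equatorial, the C3 methyl and the C7 arm are axial, and bromine sits on the ring-B face that carries C11, opposite to C7. The tertiary chloride with its neighbouring bromide (elimination, ionization), the β-bromo enone (addition–elimination) and the exocyclic enone (conjugate addition, dimerization) are all fragile, so the halogens and above all the methylene must come late. The synthesis is hard because C6 and C11 are vicinal fully substituted carbons, because C6 is stereogenic only through a remote difference between its two ring-B arms, and because a trans-diequatorial bromochloride is not what a plain diaxial addition gives in the preferred ring-B conformation. The strategy rests on the fact that both ring-B neighbours of C6, namely C1 and C5, are CH2 groups, while C2, two bonds from C6, is functionalized. A four-membered ketone made of C6, C1, C5 and a carbonyl carbon C2, attached to a finished ring-A precursor, is therefore achiral with two enantiotopic acyl–CH2 bonds, and inserting C3 and C4 into one of them builds ring B and the C6 stereocentre in one operation.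

## Retrosynthetic reasoning

C7=CH2. The exocyclic methylene of 24 is removed first, because the cross-conjugated methylene enone tolerates neither nucleophiles nor oxidants. This leads back to the β-bromo enone 20 through the Mannich base 22. The forward reaction has to functionalize C7 only, which is assured because C7 is the sole enolizable position of 20.

C8=O. Taking the oxygen off C8 gives the bromochloride 19. C8 is the only allylic CH2 of the C9=C10 bromoalkene (C11 is quaternary), so an allylic oxidation has one site to choose. It is placed after the halogenation of ring B, since a ring-B olefin would offer competing allylic positions.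

C2–Br and C3–Cl. Cutting both carbon–halogen bonds gives the diene 18. The forward step is an anti addition of bromine and chlorine to the electron-rich C2=C3 bond in the presence of the deactivated bromoalkene. It must put chloride on the tertiary carbon C3 and bromine on the face of ring B away from the axial C7 arm.

C10–Br. The vinyl bromide of 18 is traced to the ketone 15 through the enol triflate 17, and 15 to its ketal 14. Doing this before ring B is halogenated keeps strong base and low-valent nickel away from any alkyl halide. Enolization of 15 can only go toward C9.

C2=C3. The olefin of 14 comes from the enone 11 through the enol triflate 13. Conjugate reduction turns C4 into CH2 and parks the double bond at C2=C3 as an enolate; replacing the triflate by hydrogen then deletes the C2 oxygen without moving the double bond.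

C4–Si. The silyl enone 10 is the precursor of 11. The silyl group has done its work once the regiochemistry of the alkyne insertion is fixed.

C2–C3 and C4–C5 (key disconnection). Cutting these two bonds of 10 gives the achiral spiro cyclobutanone 8 and the alkyne 9. This is the only point where absolute configuration enters: the forward reaction must insert 9 into the C2–C5 bond and not into the enantiotopic C2–C1 bond. The gain is that ring B, the C3 methyl, the C2 oxygen handle and the C6 stereocentre all arise together.

C6–C1 and C5–C2 of the four-membered ring. The cyclobutanone 8 goes back through the dichloride 7 to the methylene compound 4 and dichloroketene 6, generated from 5. A [2+2] cycloaddition makes the crowded C6–C bond on a neutral alkene instead of by alkylation next to C11.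

C6=CH2 and the ketal. Compound 4 comes from the mono-ketal 3 by Wittig methylenation, and 3 from the symmetrical dione 1 and diol 2. The symmetry of 1 means that either carbonyl may be protected, and the ketal keeps C10 oxidized for the later vinyl bromide.

## Alternatives that were turned down

Alternative 1: Ring B would be closed by cutting C6–C1 and C6–C5. In the forward sense the enolate of the ester A3 (C6 is its α-carbon, C7 the ester carbon) would be alkylated twice by the bis-electrophile A2, which already carries the C2 bromide and C3 chloride, to give the cyclohexane A1. In its favour, C2 and C3 would be set in an open chain by a catalyst-controlled bromochlorination of an allylic alcohol. That is reagent control, and on the bromochloride this plan is stronger than the chosen one, which relies on substrate control in step 12. Against it, the enolate carbon is neopentyl (next to C11), and the second alkylation has to create a quaternary carbon beside another one. Both alkylations run under strongly basic conditions on a substrate that can lose HBr or HCl. The configuration of C6 would be decided in that ring closure only by 1,3- and 1,4-induction from C2 and C3, and ring A would still be open and lack C8. The chosen route offers instead a C6 made by cycloaddition, its configuration set by a catalyst, and no base-sensitive halide in the molecule until step 12.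

Alternative 2: Ring A would be closed by cutting C6–C7. The phenolic diazoketone A5 would be decomposed with acid so that the para carbon of the phenol (the future C6) attacks the diazo-bearing carbon C7 and the ring dearomatizes to the spirodienone A4. In its favour, the spiro skeleton is reached quickly, and ring A arrives with oxygen on C8 and C10, exactly where the target has its ketone and vinyl bromide. On ring-A oxidation pattern this plan is stronger than the chosen one, which needs an allylic oxidation (step 13). Against it, C6 is not a stereocentre in A4. The two enone arms of ring B would have to be told apart later by a reagent that reads only the distant C10 stereocentre. Ring B also arrives with oxygen on C3, so both the methyl group and the chlorine must be brought to a former carbonyl carbon, the two C=C bonds must be processed one at a time, and the trans bromochloride problem remains. The chosen route offers a catalytic decision on C6 in the bond-forming step, and the C3 methyl comes with the alkyne.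

Alternative 3: Ring A would be closed by cutting C6–C11. (R)-Limonene A8 would supply ring B and be bromochlorinated while its side chain is an ordinary equatorial substituent. The side chain would then be elaborated to the (Z)-trienol ether A7 (C6=C7, C8=C9, C10=C11), and heating would trigger a disrotatory 6π-electrocyclization to the dienol ether A6. In its favour, the plan is convergent and the ring closure is redox-neutral. The bromochloride would be set by a diaxial addition in its most favourable case and from the chiral pool, which is again stronger than the chosen route on C2 and C3. Against it, both termini of the triene are fully substituted (C11 with two methyl groups, C6 with two ring carbons). Two groups would have to point inward in the transition state, so the closure would need high temperature, a [1,7]-hydrogen shift from the inward methyl would compete, and a tertiary chloride next to a bromide would be unlikely to survive. The stereocentre of A8 is lost when C6 becomes sp2, so C6 would be reset only by the facial bias of C2 and C3. The oxygen would also end on C7 instead of C8, which calls for a carbonyl transposition as well as the methylenation. The chosen route has no thermal step on a halogenated intermediate and sets C6 by a catalyst.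

Key step: step 5

Assumption: the sense of induction of the chiral phosphine in step 5 cannot be predicted; the AntPhos enantiomer that cleaves the C2–C5 bond would be chosen by trial.

## Route

Step 1
Reactants: 1 2,2-dimethylcyclohexane-1,3-dione; 2 ethane-1,2-diol
Product: 3 6,6-dimethyl-1,4-dioxaspiro[4.5]decan-7-one
Conditions: 2 (1.1 equiv), p-TsOH·H2O (cat.), PhH, reflux, Dean–Stark
Reagents that add atoms: none
Why: Acid-catalysed ketalization; after the first carbonyl is protected the second is flanked by CMe2 and the dioxolane and should resist a second ketalization, so one equivalent of diol should stop at the mono-ketal.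

Step 2
Reactants: 3 6,6-dimethyl-1,4-dioxaspiro[4.5]decan-7-one
Product: 4 6,6-dimethyl-7-methylidene-1,4-dioxaspiro[4.5]decane
Conditions: Ph3PCH3Br, KOt-Bu, PhMe, 90 °C
Reagents that add atoms: methyltriphenylphosphonium bromide, C[P+](c1ccccc1)(c1ccccc1)c1ccccc1.[Br-]
Why: Wittig methylenation; the non-stabilized ylide in hot toluene is the standard answer to α-quaternary cyclohexanones, and the ketal is inert to base.

Step 3
Reactants: 4 6,6-dimethyl-7-methylidene-1,4-dioxaspiro[4.5]decane; 5 trichloroacetyl chloride
Product: 7 racemic 1,1-dichloro-6,6-(ethylenedioxy)-5,5-dimethylspiro[3.5]nonan-2-one, via dichloroketene 6 (not isolated)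
Conditions: Zn dust, POCl3, Et2O, sonication, 20 °C, slow addition of 5
Reagents that add atoms: none
Why: [2+2] cycloaddition of a ketene with a 1,1-disubstituted alkene; the ketene carbonyl carbon bonds to the terminal CH2 and the CCl2 carbon to the substituted carbon, which creates the quaternary C6 next to C11 without an alkylation; POCl3 ties up ZnCl2 and spares the ketal.

Step 4
Reactants: 7 racemic 1,1-dichloro-6,6-(ethylenedioxy)-5,5-dimethylspiro[3.5]nonan-2-one
Product: 8 6,6-(ethylenedioxy)-5,5-dimethylspiro[3.5]nonan-2-one
Conditions: Zn dust, NH4Cl, MeOH, 23 °C
Reagents that add atoms: none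
Why: Reductive dechlorination of an α,α-dichloro ketone by zinc under nearly neutral conditions; with both chlorines gone the two cyclobutanone arms are identical and 8 is achiral, so the racemic nature of 7 is of no consequence.

Step 5
Reactants: 8 6,6-(ethylenedioxy)-5,5-dimethylspiro[3.5]nonan-2-one; 9 trimethyl(prop-1-yn-1-yl)silane
Product: 10 (6R)-10,10-(ethylenedioxy)-3,11,11-trimethyl-4-(trimethylsilyl)spiro[5.5]undec-3-en-2-one
Conditions: Ni(cod)2 (10 mol %), AntPhos (20 mol %, one antipode, chosen for 6R), 9 (3 equiv), PhMe, 90 °C, sealed tube
Reagents that add atoms: none
Why: Zerovalent nickel carrying one chiral phosphine couples the C2 carbonyl of 8 with alkyne 9 by oxidative cyclization to a spiro oxanickelacyclopentene, forming C2–C3; silicon prefers the nickel-bound carbon, so the methyl-bearing carbon becomes C3 and the silyl-bearing carbon C4. β-Carbon elimination then breaks one strained acyl–CH2 bond (C2–C5 is wanted) to give a seven-membered nickelacycle, and C(sp2)–C(sp3) reductive elimination forms C4–C5 and releases the catalyst. The closest known reaction type is the nickel-catalysed insertion of internal alkynes into 3,3-disubstituted cyclobutanones, and ligand-controlled desymmetrization of cyclobutanones through the same oxidative cyclization and β-carbon elimination sequence is known for tethered π-partners. Ring B is closed as a formal [4+2] ring expansion of the four-membered ketone by two alkyne carbons, the last bond being made by reductive elimination at nickel and not by a polar cyclization. C6 becomes stereogenic only through the choice between the enantiotopic C2–C5 and C2–C1 bonds; because 8 has a mirror plane through C2, C6, C7 and C11 in which the nickelacycle lies, this choice is made by the chiral phosphine alone, which has to sense whether CMe2 or CH2 flanks the migrating arm. The step needs regioselectivity in the alkyne (secured by silicon), chemoselectivity for the strained ketone (the ketal is inert) and enantiotopic bond selection (ligand control, helped by the large steric difference between C11 and C7, but untested on a substrate with vicinal quaternary carbons).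

Step 6
Reactants: 10 (6R)-10,10-(ethylenedioxy)-3,11,11-trimethyl-4-(trimethylsilyl)spiro[5.5]undec-3-en-2-one
Product: 11 (6S)-10,10-(ethylenedioxy)-3,11,11-trimethylspiro[5.5]undec-3-en-2-one
Conditions: Bu4NF·3H2O, DMSO, 60–80 °C
Reagents that add atoms: none
Why: Fluoride-promoted protodesilylation of a vinylsilane; the β-acyl group polarizes the C4–Si bond, the pentacoordinate silicate is protonated at C4 by the water present, and ketal and enone are stable to fluoride; the descriptor at C6 changes only because the priorities change.

Step 7
Reactants: 11 (6S)-10,10-(ethylenedioxy)-3,11,11-trimethylspiro[5.5]undec-3-en-2-one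
Product: 13 (6S)-10,10-(ethylenedioxy)-3,11,11-trimethylspiro[5.5]undec-2-en-2-yl trifluoromethanesulfonate, via lithium enolate 12 (not isolated)
Conditions: LiBH(s-Bu)3, THF, −78 °C; then PhNTf2, −78 → 23 °C
Reagents that add atoms: N-phenylbis(trifluoromethanesulfonimide), O=S(=O)(N(c1ccccc1)S(=O)(=O)C(F)(F)F)C(F)(F)F
Why: Conjugate hydride reduction of a cyclohexenone with an unsubstituted β-carbon by a bulky trialkylborohydride gives the tetrasubstituted enolate regiospecifically; O-triflation fixes the double bond at C2=C3 and leaves C4 as CH2.

Step 8
Reactants: 13 (6S)-10,10-(ethylenedioxy)-3,11,11-trimethylspiro[5.5]undec-2-en-2-yl trifluoromethanesulfonate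
Product: 14 (6S)-10,10-(ethylenedioxy)-3,11,11-trimethylspiro[5.5]undec-2-ene
Conditions: Pd(OAc)2 (5 mol %), PPh3 (10 mol %), HCO2H, Bu3N, DMF, 60 °C
Reagents that add atoms: none
Why: Palladium-catalysed formate reduction of an enol triflate (oxidative addition, formate exchange, decarboxylation, C–H reductive elimination) replaces the triflate by hydrogen without moving the double bond, and the buffered medium spares the ketal.

Step 9
Reactants: 14 (6S)-10,10-(ethylenedioxy)-3,11,11-trimethylspiro[5.5]undec-2-ene
Product: 15 (6S)-3,11,11-trimethylspiro[5.5]undec-2-en-10-one
Conditions: 1 M HCl (aq), THF, 23 °C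
Reagents that add atoms: water, O
Why: Acid-catalysed ketal hydrolysis; dilute acid at room temperature should not hydrate or shift the trisubstituted olefin.

Step 10
Reactants: 15 (6S)-3,11,11-trimethylspiro[5.5]undec-2-en-10-one
Product: 17 (6S)-3,11,11-trimethylspiro[5.5]undeca-2,9-dien-10-yl trifluoromethanesulfonate, via potassium enolate 16 (not isolated)
Conditions: KN(SiMe3)2, THF, −78 °C; then PhNTf2, −78 → 0 °C
Reagents that add atoms: N-phenylbis(trifluoromethanesulfonimide), O=S(=O)(N(c1ccccc1)S(=O)(=O)C(F)(F)F)C(F)(F)F
Why: Enolization can only go toward C9 because C11 is quaternary, and O-sulfonylation of the enolate is insensitive to the crowding at C10; no alkyl halide is yet present to suffer from the strong base.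

Step 11
Reactants: 17 (6S)-3,11,11-trimethylspiro[5.5]undeca-2,9-dien-10-yl trifluoromethanesulfonate
Product: 18 (6S)-10-bromo-3,11,11-trimethylspiro[5.5]undeca-2,9-diene
Conditions: Ni(cod)2 (10 mol %), LiBr (2 equiv), DMA/THF 1:3, 23 °C
Reagents that add atoms: lithium bromide, [Li+].[Br-]
Why: Nickel-catalysed halide exchange of an enol triflate (C–O oxidative addition, triflate/bromide exchange at nickel, C–Br reductive elimination); it is run before ring B is halogenated so that low-valent nickel meets no C(sp3)–halogen bond.

Step 12
Reactants: 18 (6S)-10-bromo-3,11,11-trimethylspiro[5.5]undeca-2,9-diene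
Product: 19 (2S,3S,6S)-2,10-dibromo-3-chloro-3,11,11-trimethylspiro[5.5]undec-9-ene
Conditions: NBS (1.05 equiv), HCl (4 M in dioxane, 1.1 equiv), CH2Cl2, −78 → −40 °C
Reagents that add atoms: N-bromosuccinimide, O=C1CCC(=O)N1Br; hydrogen chloride, Cl
Why: Electrophilic anti addition of Br–Cl, formed in the flask, to the electron-rich C2=C3 bond, the bromoalkene being deactivated. With C11 equatorial and the C7 methylene axial on ring B, the bromonium ion should form on the face opposite C7, and chloride should open it at the tertiary carbon C3 from the C7 side; the competing axial attack at C2 is anti-Markovnikov and is obstructed by the same C7 methylene. This gives C2–Br (S) and C3–Cl (S) trans, both equatorial.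

Step 13
Reactants: 19 (2S,3S,6S)-2,10-dibromo-3-chloro-3,11,11-trimethylspiro[5.5]undec-9-ene
Product: 20 (2S,3S,6R)-2,10-dibromo-3-chloro-3,11,11-trimethylspiro[5.5]undec-9-en-8-one
Conditions: Rh2(cap)4 (cap = caprolactamate, 1 mol %), t-BuOOH (5 equiv), K2CO3 (0.5 equiv), CH2Cl2, 23 °C
Reagents that add atoms: tert-butyl hydroperoxide, CC(C)(C)OO
Why: Allylic C–H oxidation (hydrogen abstraction by the tert-butylperoxyl radical, mixed peroxide, elimination) at C8, the only allylic CH2 because C11 is quaternary; alkyl halides are inert to the peroxyl radical, and the changed descriptor at C6 reflects priorities only.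

Step 14
Reactants: 20 (2S,3S,6R)-2,10-dibromo-3-chloro-3,11,11-trimethylspiro[5.5]undec-9-en-8-one
Product: 22 (2S,3S,6S)-2,10-dibromo-3-chloro-7-[(dimethylamino)methyl]-3,11,11-trimethylspiro[5.5]undec-9-en-8-one (both C7 epimers), via lithium dienolate 21 (not isolated)
Conditions: LiN(SiMe3)2, THF, −78 °C; then Me2N=CH2+ I−, −78 → 0 °C
Reagents that add atoms: N,N-dimethylmethyleneiminium iodide (Eschenmoser's salt), C=[N+](C)C.[I-]
Why: Kinetic α′-deprotonation at C7, the only enolizable position since the γ-carbon C11 is quaternary, gives the cross-conjugated dienolate, which adds to the iminium salt in a Mannich reaction; the hindered amide base and the low temperature protect the β-bromo enone and the ring-B halides, and the C7 epimers converge in the next step.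

Step 15
Reactants: 22 (2S,3S,6S)-2,10-dibromo-3-chloro-7-[(dimethylamino)methyl]-3,11,11-trimethylspiro[5.5]undec-9-en-8-one
Product: 24 (2S,3S,6S)-2,10-dibromo-3-chloro-3,11,11-trimethyl-7-methylidenespiro[5.5]undec-9-en-8-one, via ammonium iodide 23 (not isolated)
Conditions: MeI, CH2Cl2, 23 °C; then NaHCO3 (aq), 23 °C
Reagents that add atoms: none
Why: N-Methylation followed by E1cB loss of trimethylamine gives the exocyclic enone under weakly basic conditions; the methylene cannot migrate into the ring because C6 is quaternary.

## Compound list

1 | 2,2-dimethylcyclohexane-1,3-dione | CC1(C)C(=O)CCCC1=O | starting material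
2 | ethane-1,2-diol | OCCO | starting material
3 | 6,6-dimethyl-1,4-dioxaspiro[4.5]decan-7-one | CC1(C)C(=O)CCCC12OCCO2 | intermediate
4 | 6,6-dimethyl-7-methylidene-1,4-dioxaspiro[4.5]decane | C=C1CCCC2(OCCO2)C1(C)C | intermediate
5 | trichloroacetyl chloride | ClC(Cl)(Cl)C(Cl)=O | starting material
6 | dichloroketene | ClC(Cl)=C=O | intermediate
7 | racemic 1,1-dichloro-6,6-(ethylenedioxy)-5,5-dimethylspiro[3.5]nonan-2-one | O=C1CC2(CCCC3(OCCO3)C2(C)C)C1(Cl)Cl | intermediate
8 | 6,6-(ethylenedioxy)-5,5-dimethylspiro[3.5]nonan-2-one (achiral) | O=C1CC2(C1)CCCC3(OCCO3)C2(C)C | intermediate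
9 | trimethyl(prop-1-yn-1-yl)silane | CC#C[Si](C)(C)C | starting material
10 | (6R)-10,10-(ethylenedioxy)-3,11,11-trimethyl-4-(trimethylsilyl)spiro[5.5]undec-3-en-2-one | C1CCC3(OCCO3)C(C)(C)[C@]12CC([Si](C)(C)C)=C(C)C(=O)C2 | intermediate
11 | (6S)-10,10-(ethylenedioxy)-3,11,11-trimethylspiro[5.5]undec-3-en-2-one | C1CCC3(OCCO3)C(C)(C)[C@]12CC=C(C)C(=O)C2 | intermediate
12 | lithium (6S)-10,10-(ethylenedioxy)-3,11,11-trimethylspiro[5.5]undec-2-en-2-olate | C1CCC3(OCCO3)C(C)(C)[C@]12CCC(C)=C([O-])C2.[Li+] | intermediate
13 | (6S)-10,10-(ethylenedioxy)-3,11,11-trimethylspiro[5.5]undec-2-en-2-yl trifluoromethanesulfonate | C1CCC3(OCCO3)C(C)(C)[C@]12CCC(C)=C(OS(=O)(=O)C(F)(F)F)C2 | intermediate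
14 | (6S)-10,10-(ethylenedioxy)-3,11,11-trimethylspiro[5.5]undec-2-ene | C1CCC3(OCCO3)C(C)(C)[C@]12CCC(C)=CC2 | intermediate
15 | (6S)-3,11,11-trimethylspiro[5.5]undec-2-en-10-one | C1CCC(=O)C(C)(C)[C@]12CCC(C)=CC2 | intermediate
16 | potassium (6S)-3,11,11-trimethylspiro[5.5]undeca-2,9-dien-10-olate | C1CC=C([O-])C(C)(C)[C@]12CCC(C)=CC2.[K+] | intermediate
17 | (6S)-3,11,11-trimethylspiro[5.5]undeca-2,9-dien-10-yl trifluoromethanesulfonate | C1CC=C(OS(=O)(=O)C(F)(F)F)C(C)(C)[C@]12CCC(C)=CC2 | intermediate
18 | (6S)-10-bromo-3,11,11-trimethylspiro[5.5]undeca-2,9-diene | C1CC=C(Br)C(C)(C)[C@]12CCC(C)=CC2 | intermediate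
19 | (2S,3S,6S)-2,10-dibromo-3-chloro-3,11,11-trimethylspiro[5.5]undec-9-ene | C1CC=C(Br)C(C)(C)[C@]12CC[C@](C)(Cl)[C@@H](Br)C2 | intermediate
20 | (2S,3S,6R)-2,10-dibromo-3-chloro-3,11,11-trimethylspiro[5.5]undec-9-en-8-one | C1C(=O)C=C(Br)C(C)(C)[C@]12CC[C@](C)(Cl)[C@@H](Br)C2 | intermediate
21 | lithium (2S,3S,6S)-2,10-dibromo-3-chloro-3,11,11-trimethylspiro[5.5]undeca-7,9-dien-8-olate | C1=C([O-])C=C(Br)C(C)(C)[C@]12CC[C@](C)(Cl)[C@@H](Br)C2.[Li+] | intermediate
22 | (2S,3S,6S)-2,10-dibromo-3-chloro-7-[(dimethylamino)methyl]-3,11,11-trimethylspiro[5.5]undec-9-en-8-one (C7 epimers) | CN(C)CC1C(=O)C=C(Br)C(C)(C)[C@]12CC[C@](C)(Cl)[C@@H](Br)C2 | intermediate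
23 | {[(2S,3S,6S)-2,10-dibromo-3-chloro-3,11,11-trimethyl-8-oxospiro[5.5]undec-9-en-7-yl]methyl}trimethylammonium iodide (C7 epimers) | C[N+](C)(C)CC1C(=O)C=C(Br)C(C)(C)[C@]12CC[C@](C)(Cl)[C@@H](Br)C2.[I-] | intermediate
24 | (2S,3S,6S)-2,10-dibromo-3-chloro-3,11,11-trimethyl-7-methylidenespiro[5.5]undec-9-en-8-one | C=C1C(=O)C=C(Br)C(C)(C)[C@]12CC[C@](C)(Cl)[C@@H](Br)C2 | target

## Step count and least certain steps

Total: 15 steps. Longest linear sequence: 15 steps from 1 (the route is fully linear; 2, 5 and 9 are commercial reagents added on the way).

Step 5 (key step). The most likely failure is weak discrimination between the two enantiotopic acyl–CH2 bonds. The nickelacycle lies in the mirror plane of 8, and the two possible orientations of the oxidative cyclization (oxygen toward C11 or toward C7) lead to opposite enantiomers for the same ligand twist, so selectivity erodes unless one orientation dominates. Slow insertion at the doubly neopentyl cyclobutanone, with alkyne oligomerization taking over, is the second concern. Fallback: starting from 8 and 9, the insertion would be run with the achiral catalyst Ni(cod)2/PCy3 to give the racemic silyl enone F1. The enantiomers would then be separated by preparative chromatography on a chiral stationary phase, which delivers 10 and its (6S)-enantiomer F2; the route is rejoined at 10.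

Step 12. The most likely failure is poor facial or positional selectivity in the bromonium opening. The path to 19 passes through a twist-boat-like opening at C3, whereas a bromonium ion on the C7 face can be opened at C3 in the ideal diaxial sense, and diaxial attack at C2 on the favoured bromonium ion is also conceivable. Fallback: single-pass stereocontrol would be given up for a separation and recycling loop. Starting from the crude product of step 12, the diaxial diastereomer (2R,3R,6S)-2,10-dibromo-3-chloro-3,11,11-trimethylspiro[5.5]undec-9-ene F3 would be separated from 19 by chromatography and returned to the diene by zinc-mediated reductive anti-elimination (Zn dust, EtOH, cat. AcOH). The route is rejoined at 18, which is resubmitted.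

Step 6. The most likely failure is sluggish C–Si cleavage, because the developing carbanion character at C4 is not conjugated with the carbonyl. More forcing basic conditions would then cause deconjugation or self-condensation of the enone. Fallback: the silyl group would be changed in the key step. Starting from 8, benzyl(dimethyl)(prop-1-yn-1-yl)silane F4 (from propynylmagnesium bromide and benzylchlorodimethylsilane) would be inserted under the conditions of step 5 to give the benzyldimethylsilyl enone F5. Fluoride removes the benzyl group first, and the resulting fluorosilane or silanol is protodesilylated with Bu4NF in THF at room temperature; the route is rejoined at 11.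

Step 13. The most likely failure is slow hydrogen abstraction next to the electron-poor bromoalkene. That would allow over-oxidation, or trapping of the allyl radical at C10 with loss of bromide. Fallback: starting from 19, a Wohl–Ziegler bromination (NBS, benzoyl peroxide, PhCF3, 80 °C) would give the allylic bromide (2S,3S,6R)-2,8,10-tribromo-3-chloro-3,11,11-trimethylspiro[5.5]undec-9-ene F6. A Kornblum-type oxidation with N-methylmorpholine N-oxide in MeCN would then convert it into the enone; the route is rejoined at 20.

Step 11. The most likely failure is slow oxidative addition or halide exchange at the triflate flanked by the quaternary C11, which would lead to reduction of the triflate or to homocoupling. Fallback: starting from ketone 15, condensation with hydrazine hydrate (EtOH, Et3N, reflux) would give the hydrazone F7. Its oxidation in the manner of the Barton vinyl halide synthesis (CuBr2, Et3N, MeOH) would give the vinyl bromide directly; the route is rejoined at 18.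

## Further compounds

F1 | step 5 | racemic 10,10-(ethylenedioxy)-3,11,11-trimethyl-4-(trimethylsilyl)spiro[5.5]undec-3-en-2-one | C1CCC3(OCCO3)C(C)(C)C12CC([Si](C)(C)C)=C(C)C(=O)C2
F2 | step 5 | (6S)-10,10-(ethylenedioxy)-3,11,11-trimethyl-4-(trimethylsilyl)spiro[5.5]undec-3-en-2-one | C1CCC3(OCCO3)C(C)(C)[C@@]12CC([Si](C)(C)C)=C(C)C(=O)C2
F3 | step 12 | (2R,3R,6S)-2,10-dibromo-3-chloro-3,11,11-trimethylspiro[5.5]undec-9-ene | C1CC=C(Br)C(C)(C)[C@]12CC[C@@](C)(Cl)[C@H](Br)C2
F4 | step 6 | benzyl(dimethyl)(prop-1-yn-1-yl)silane | CC#C[Si](C)(C)Cc1ccccc1
F5 | step 6 | (6R)-4-(benzyldimethylsilyl)-10,10-(ethylenedioxy)-3,11,11-trimethylspiro[5.5]undec-3-en-2-one | C1CCC3(OCCO3)C(C)(C)[C@]12CC([Si](C)(C)Cc4ccccc4)=C(C)C(=O)C2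
F6 | step 13 | (2S,3S,6R)-2,8,10-tribromo-3-chloro-3,11,11-trimethylspiro[5.5]undec-9-ene (C8 epimers) | C1C(Br)C=C(Br)C(C)(C)[C@]12CC[C@](C)(Cl)[C@@H](Br)C2
F7 | step 11 | (6S)-3,11,11-trimethylspiro[5.5]undec-2-en-10-one hydrazone | C1CCC(=NN)C(C)(C)[C@]12CCC(C)=CC2
A1 | alternative 1 | methyl (1R,3S,4S)-3-bromo-1-(3-bromo-2-methylbut-3-en-2-yl)-4-chloro-4-methylcyclohexane-1-carboxylate | C=C(Br)C(C)(C)[C@@]1(C(=O)OC)CC[C@](C)(Cl)[C@@H](Br)C1
A2 | alternative 1 | (2S,3S)-2-bromo-3-chloro-5-iodo-3-methylpentyl trifluoromethanesulfonate | ICC[C@](C)(Cl)[C@@H](Br)COS(=O)(=O)C(F)(F)F
A3 | alternative 1 | methyl 4-bromo-3,3-dimethylpent-4-enoate | COC(=O)CC(C)(C)C(Br)=C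
A4 | alternative 2 | 10-[(tert-butyldimethylsilyl)oxy]-11,11-dimethylspiro[5.5]undeca-1,4-diene-3,8-dione | O=C1C=CC2(C=C1)CC(=O)CC(O[Si](C)(C)C(C)(C)C)C2(C)C
A5 | alternative 2 | 4-[(tert-butyldimethylsilyl)oxy]-1-diazo-5-(4-hydroxyphenyl)-5-methylhexan-2-one | [N-]=[N+]=CC(=O)CC(O[Si](C)(C)C(C)(C)C)C(C)(C)c1ccc(O)cc1
A6 | alternative 3 | tert-butyl{[(2S,3S,6R)-2,10-dibromo-3-chloro-3,11,11-trimethylspiro[5.5]undeca-7,9-dien-7-yl]oxy}dimethylsilane | CC(C)(C)[Si](C)(C)OC1=CC=C(Br)C(C)(C)[C@]12CC[C@](C)(Cl)[C@@H](Br)C2
A7 | alternative 3 | tert-butyl{[(2Z)-4-bromo-1-[(3S,4S)-3-bromo-4-chloro-4-methylcyclohexylidene]-5-methylhexa-2,4-dien-1-yl]oxy}dimethylsilane | CC(C)=C(Br)/C=C\C(O[Si](C)(C)C(C)(C)C)=C1CC[C@](C)(Cl)[C@@H](Br)C1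
A8 | alternative 3 | (R)-limonene, (4R)-1-methyl-4-(prop-1-en-2-yl)cyclohex-1-ene | CC1=CC[C@@H](CC1)C(C)=C
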